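## Retrosynthetic overview

1. Feature: in the 2,3-dihydrobenzofuran (O1, C2, C3, C3a, C4–C7, C7a), C3, C2 and the C(CH3)2OH carbon with its two methyls make one five-carbon isoprene unit. It is joined to arene carbon C3a and to the adjacent oxygen O1, so the furan ring equals isoprene plus an ortho-iodophenol.
2. Late disconnections: the C5–prenyl bond (C-alkylation at the only ring CH left), the MOM group on O4, and the tertiary OH (Markovnikov hydration of a C2 isopropenyl group while it is the only alkene present).
3. Key disconnection: C3a–C3 and O1–C2 are made together by an enantioselective palladium-catalysed diene heteroannulation, which also sets C2 as (S).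
4. The iodophenol comes from phloroglucinol by C-acylation, MOM protection of the para OH and mono-iodination; the two ring CH positions are equivalent by symmetry, so there is no regiochemical question.
5. Ring order: both benzene rings are purchased, and the dihydrofuran ring is the only ring formed (step 4).

Key step: step 4

Assumption: the sense of induction of the chiral ligand on this hindered iodide cannot be predicted with certainty. Both ligand antipodes are accessible, and the one that delivers (2S)-7 is used, with the configuration to be checked at compound 7.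

## Route

Step 1
Reactants: 1 phloroglucinol; 2 3-(4-methoxyphenyl)propanoic acid
Product: 3 3-(4-methoxyphenyl)-1-(2,4,6-trihydroxyphenyl)propan-1-one
Conditions: BF3·OEt2 (neat, excess), 85 °C; aq NaOAc work-up
Reagents that add atoms: none
Why: Friedel–Crafts C-acylation with the free acid as acyl donor should stop at the mono-ketone because the chelated acyl group deactivates the ring, and the anisyl ring of 2 is far less nucleophilic than phloroglucinol, so indanone closure should not compete.

Step 2
Reactants: 3 3-(4-methoxyphenyl)-1-(2,4,6-trihydroxyphenyl)propan-1-one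
Product: 4 1-[2,6-dihydroxy-4-(methoxymethoxy)phenyl]-3-(4-methoxyphenyl)propan-1-one
Conditions: MOMCl (1.05 equiv), iPr2NEt (1.2 equiv), THF, 0 °C
Reagents that add atoms: chloromethyl methyl ether (MOMCl), COCCl
Why: In this Williamson-type O-alkylation (MOM ether formation) the 4-OH is the most acidic hydroxyl and the only one that cannot hydrogen-bond to the ketone, so one equivalent of MOMCl should react there first.

Step 3
Reactants: 4 1-[2,6-dihydroxy-4-(methoxymethoxy)phenyl]-3-(4-methoxyphenyl)propan-1-one
Product: 5 1-[2,6-dihydroxy-3-iodo-4-(methoxymethoxy)phenyl]-3-(4-methoxyphenyl)propan-1-one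
Conditions: NIS (1.0 equiv), MeCN, −20 to 0 °C, dark
Reagents that add atoms: N-iodosuccinimide, O=C1CCC(=O)N1I
Why: In this electrophilic aromatic iodination C3 and C5 are identical by symmetry and activated by three oxygen donors, so no acid additive is needed (MOM is safe), and one equivalent of NIS at low temperature should hold the reaction at the mono-iodide.

Step 4
Reactants: 5 1-[2,6-dihydroxy-3-iodo-4-(methoxymethoxy)phenyl]-3-(4-methoxyphenyl)propan-1-one; 6 isoprene
Product: 7 1-[(2S)-6-hydroxy-4-(methoxymethoxy)-2-(prop-1-en-2-yl)-2,3-dihydrobenzofuran-7-yl]-3-(4-methoxyphenyl)propan-1-one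
Conditions: Pd2(dba)3·CHCl3 (5 mol %), enantiopure tert-butanesulfinamide-derived 2-(dialkylphosphino)aryl monophosphine L* (Sadphos class, 20 mol %), NaOPh (2.5 equiv), isoprene (5 equiv), toluene, sealed tube, 60 °C
Reagents that add atoms: none
Why: Zerovalent palladium inserts into the C–I bond of 5, the aryl–palladium species adds across the unsubstituted vinyl group of isoprene with the aryl carbon going to the terminal CH2 (bond C3a–C3), and the resulting π-allyl palladium over C2, C(CH3) and CH2 is captured at C2 by the neighbouring phenoxide (bond O1–C2), which returns zerovalent palladium. The closest known reaction type is the Larock-type heteroannulation of 1,3-dienes with ortho-halophenols (a Heck insertion/Tsuji–Trost etherification cascade), which is established with isoprene and in enantioselective form with chiral monophosphines and is applied here to a more hindered iodide flanked by two oxygens. The dihydrofuran ring closes in the 5-exo mode, with oxygen attacking the internal allyl carbon and leaving the isopropenyl group outside the ring, whereas attack at the far CH2 would need a seven-membered ring and should be much slower. C2 is controlled by the ligand: the two diastereomeric π-allyl complexes can interconvert by π–σ–π slippage through the unsubstituted CH2 terminus, so C–O bond formation through the better-matched complex decides the configuration, (S) with the chosen antipode. The step needs insertion at the vinyl rather than the 1,1-disubstituted alkene, which the methyl group secures sterically, and ring closure by a single oxygen, which the substrate secures because O4 carries MOM and the second free OH lies para to the iodine-bearing carbon and cannot reach the allyl unit. Ketone, MOM ether and anisyl ring are inert to the mild phenoxide base, and excess diene should favour insertion over hydrodeiodination.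

Step 5
Reactants: 7 1-[(2S)-6-hydroxy-4-(methoxymethoxy)-2-(prop-1-en-2-yl)-2,3-dihydrobenzofuran-7-yl]-3-(4-methoxyphenyl)propan-1-one
Product: 8 1-[(2S)-6-hydroxy-2-(2-hydroxypropan-2-yl)-4-(methoxymethoxy)-2,3-dihydrobenzofuran-7-yl]-3-(4-methoxyphenyl)propan-1-one
Conditions: Co(acac)2 (20 mol %), PhSiH3 (2.5 equiv), O2 (1 atm), THF, rt
Reagents that add atoms: dioxygen, O=O
Why: In this Mukaiyama hydration a cobalt hydride transfers a hydrogen atom to the terminal CH2 of the only alkene, the tertiary radical is trapped by O2 and the peroxy species is reduced by the silane to the tertiary alcohol, all without touching C2, so (S) is kept.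

Step 6
Reactants: 8 1-[(2S)-6-hydroxy-2-(2-hydroxypropan-2-yl)-4-(methoxymethoxy)-2,3-dihydrobenzofuran-7-yl]-3-(4-methoxyphenyl)propan-1-one
Product: 9 1-[(2S)-4,6-dihydroxy-2-(2-hydroxypropan-2-yl)-2,3-dihydrobenzofuran-7-yl]-3-(4-methoxyphenyl)propan-1-one
Conditions: HCl (cat., aq), MeOH, 40 °C
Reagents that add atoms: none
Why: Acid-catalysed acetal exchange with methanol cleaves the aryl MOM ether at an acidity well below that needed to ionise the tertiary alcohol, whose cation is disfavoured by the β-aryloxy group, so dehydration, ring expansion and loss of configuration at C2 should not occur.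

Step 7
Reactants: 9 1-[(2S)-4,6-dihydroxy-2-(2-hydroxypropan-2-yl)-2,3-dihydrobenzofuran-7-yl]-3-(4-methoxyphenyl)propan-1-one; 10 1-bromo-3-methylbut-2-ene (prenyl bromide)
Product: 11 1-[(2S)-4,6-dihydroxy-2-(2-hydroxypropan-2-yl)-5-(3-methylbut-2-en-1-yl)-2,3-dihydrobenzofuran-7-yl]-3-(4-methoxyphenyl)propan-1-one (target)
Conditions: 10 (1.05 equiv), KOH (2.2 equiv), MeOH–H2O, 0 °C to rt
Reagents that add atoms: none
Why: This is C-alkylation of an ambident acylphloroglucinol-type phenoxide (SN2 on prenyl bromide): in a protic medium the oxygens are shielded by hydrogen bonding, so carbon C5, flanked by O4 and O6 and the only ring CH left, should take the prenyl group, while the tertiary alcohol and C2 are inert to cold aqueous base.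

## Compound list

1 | phloroglucinol | Oc1cc(O)cc(O)c1 | starting material
2 | 3-(4-methoxyphenyl)propanoic acid | COc1ccc(CCC(=O)O)cc1 | starting material
3 | 3-(4-methoxyphenyl)-1-(2,4,6-trihydroxyphenyl)propan-1-one | COc1ccc(CCC(=O)c2c(O)cc(O)cc2O)cc1 | intermediate
4 | 1-[2,6-dihydroxy-4-(methoxymethoxy)phenyl]-3-(4-methoxyphenyl)propan-1-one | COc1ccc(CCC(=O)c2c(O)cc(OCOC)cc2O)cc1 | intermediate
5 | 1-[2,6-dihydroxy-3-iodo-4-(methoxymethoxy)phenyl]-3-(4-methoxyphenyl)propan-1-one | COc1ccc(CCC(=O)c2c(O)cc(OCOC)c(I)c2O)cc1 | intermediate
6 | isoprene | C=CC(C)=C | starting material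
7 | 1-[(2S)-6-hydroxy-4-(methoxymethoxy)-2-(prop-1-en-2-yl)-2,3-dihydrobenzofuran-7-yl]-3-(4-methoxyphenyl)propan-1-one | COc1ccc(CCC(=O)c2c(O)cc(OCOC)c3c2O[C@H](C(C)=C)C3)cc1 | intermediate
8 | 1-[(2S)-6-hydroxy-2-(2-hydroxypropan-2-yl)-4-(methoxymethoxy)-2,3-dihydrobenzofuran-7-yl]-3-(4-methoxyphenyl)propan-1-one | COc1ccc(CCC(=O)c2c(O)cc(OCOC)c3c2O[C@H](C(C)(C)O)C3)cc1 | intermediate
9 | 1-[(2S)-4,6-dihydroxy-2-(2-hydroxypropan-2-yl)-2,3-dihydrobenzofuran-7-yl]-3-(4-methoxyphenyl)propan-1-one | COc1ccc(CCC(=O)c2c(O)cc(O)c3c2O[C@H](C(C)(C)O)C3)cc1 | intermediate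
10 | 1-bromo-3-methylbut-2-ene | CC(C)=CCBr | starting material
11 | 1-[(2S)-4,6-dihydroxy-2-(2-hydroxypropan-2-yl)-5-(3-methylbut-2-en-1-yl)-2,3-dihydrobenzofuran-7-yl]-3-(4-methoxyphenyl)propan-1-one | COc1ccc(CCC(=O)c2c(O)c(CC=C(C)C)c(O)c3c2O[C@H](C(C)(C)O)C3)cc1 | target

Total step count: 7. Longest linear sequence: 7 steps (from phloroglucinol 1).

## Steps most likely to fail

(a) Step 4, the heteroannulation.
- Risk: oxidative addition may be slow at the C–I bond crowded by two ortho oxygens, with hydrodeiodination taking over. Insertion may occur at the methyl-bearing alkene of isoprene, or facial discrimination in the C–O bond formation may be insufficient.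
- Fallback, from 4 back to 8, free of palladium and bypassing steps 3–5: C-alkylation of 4 with prenyl bromide 10 (KOH, MeOH–H2O, 0 °C) at one of its two equivalent ring CH positions would give 1-[2,6-dihydroxy-4-(methoxymethoxy)-3-(3-methylbut-2-en-1-yl)phenyl]-3-(4-methoxyphenyl)propan-1-one F1.
- Shi epoxidation of the trisubstituted alkene (D-fructose-derived ketone catalyst, KHSO5, K2CO3 buffer, MeCN–dimethoxymethane–H2O, 0 °C) should give 1-[3-{[(2R)-3,3-dimethyloxiran-2-yl]methyl}-2,6-dihydroxy-4-(methoxymethoxy)phenyl]-3-(4-methoxyphenyl)propan-1-one F2.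
- In the basic medium the adjacent phenoxide should open this epoxide at its secondary carbon in a 5-exo-tet closure with inversion, giving (S)-8 directly.

(b) Step 7, the C-prenylation.
- Risk: O-alkylation at O4 may compete, and a second alkylation at C5 with loss of aromaticity is possible.
- Fallback, from 9 back to 11: palladium-catalysed O-alkylation of the non-chelated 4-OH with tert-butyl 2-methylbut-3-en-2-yl carbonate (Pd(PPh3)4, THF, 0 °C) attacks the more substituted allyl terminus. It would give 1-[(2S)-6-hydroxy-2-(2-hydroxypropan-2-yl)-4-[(2-methylbut-3-en-2-yl)oxy]-2,3-dihydrobenzofuran-7-yl]-3-(4-methoxyphenyl)propan-1-one F3.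
- A thermal aromatic Claisen rearrangement (toluene, 110 °C) then carries the allyl unit with transposition to C5, the only open ortho position. After tautomerisation this leaves the linear prenyl group of 11.

(c) Step 5, the hydration.
- Risk: the alkene may simply be reduced by a second hydrogen-atom transfer, the peroxide stage may not be fully reduced, or the electron-rich phenol ring may be oxidised by cobalt and O2.
- Fallback, from 7 back to 8, ionic rather than radical: oxymercuration (Hg(OAc)2, THF–H2O, rt) places OH on the tertiary carbon and mercury on CH2. It would give 1-[(2S)-2-[1-(acetoxymercurio)-2-hydroxypropan-2-yl]-6-hydroxy-4-(methoxymethoxy)-2,3-dihydrobenzofuran-7-yl]-3-(4-methoxyphenyl)propan-1-one F4, as epimers at a carbinol carbon that loses its chirality in the next operation.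
- Demercuration (NaBH4, aq NaOH, 0 °C) then gives 8. Under these conditions the ketone is protected as part of the chelated phenoxide, and any reversible ring mercuration is erased in the same reduction.

## Further compounds

F1 | step 4 | 1-[2,6-dihydroxy-4-(methoxymethoxy)-3-(3-methylbut-2-en-1-yl)phenyl]-3-(4-methoxyphenyl)propan-1-one | COc1ccc(CCC(=O)c2c(O)cc(OCOC)c(CC=C(C)C)c2O)cc1
F2 | step 4 | 1-[3-{[(2R)-3,3-dimethyloxiran-2-yl]methyl}-2,6-dihydroxy-4-(methoxymethoxy)phenyl]-3-(4-methoxyphenyl)propan-1-one | COc1ccc(CCC(=O)c2c(O)cc(OCOC)c(C[C@H]3OC3(C)C)c2O)cc1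
F3 | step 7 | 1-[(2S)-6-hydroxy-2-(2-hydroxypropan-2-yl)-4-[(2-methylbut-3-en-2-yl)oxy]-2,3-dihydrobenzofuran-7-yl]-3-(4-methoxyphenyl)propan-1-one | COc1ccc(CCC(=O)c2c(O)cc(OC(C)(C)C=C)c3c2O[C@H](C(C)(C)O)C3)cc1
F4 | step 5 | 1-[(2S)-2-[1-(acetoxymercurio)-2-hydroxypropan-2-yl]-6-hydroxy-4-(methoxymethoxy)-2,3-dihydrobenzofuran-7-yl]-3-(4-methoxyphenyl)propan-1-one | COc1ccc(CCC(=O)c2c(O)cc(OCOC)c3c2O[C@H](C(C)(O)C[Hg]OC(C)=O)C3)cc1
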